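**Retrosynthetic overview**

1. The target is read with an all-cis upper unit (2R,3R,4S) and a (2R,3R) lower unit; rings are named A (phloroglucinol), B (catechol) and C (pyran) in the upper unit, D, E (pyrogallol) and F (pyran) in the lower unit, and G (galloyl).
2. Last disconnection: one hydrogenolysis removes twelve benzyl ethers and a benzyl carbonate on the upper O3.
3. Key disconnection: ring C is opened across C4–C3 and O1–C2 into the o-quinone methide of ring A (heterodiene O1=C8a–C4a=C4, with C4 already bonded to C8 of ring D) and the (Z)-enol carbonate of the ring B arylacetaldehyde (C2=C3), joined by a hetero-Diels–Alder reaction.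
4. Enabling feature: O1–C8a–C4a–C4 of ring C is the ortho-hydroxybenzyl array of ring A (a latent o-quinone methide); the 2,3-cis-3,4-cis triad C2/C3/C4 is what an endo [4+2] addition of a (Z)-alkene gives; the C4' oxygen of ring B, para to C2, steers O1 to C2.
5. The quinone methide precursor is a benzhydrol made by ortho-hydroxyalkylation of 3,5-bis(benzyloxy)phenol with the C8 aldehyde of octa-O-benzyl-EGCG, which is assembled from penta-O-benzyl-(−)-epigallocatechin and 3,4,5-tris(benzyloxy)benzoic acid; rings A, B, D, E, F and G are bought in, and ring C is the only ring made and is closed last.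

Key step: step 8

The enantiomer of the acid in step 8 is chosen so that it is the matched catalyst for attack on the methide face that leads to (4S).

**Route**

Step 1
Reactants: 1 (−)-epigallocatechin (EGC)
Product: 2 penta-O-benzyl-EGC
Conditions: BnBr (6 equiv), K2CO3, Bu4NI (cat.), DMF, 0 °C → rt, argon
Reagents that add atoms: benzyl bromide BrCc1ccccc1
Why: Williamson etherification in which K2CO3 deprotonates only the five phenols, so the secondary 3-OH and the (2R,3R) stereocentres stay untouched (oxygen excluded and no heating, to avoid pyrogallol oxidation and C2 epimerisation).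

Step 2
Reactants: 2 penta-O-benzyl-EGC; 3 3,4,5-tris(benzyloxy)benzoic acid
Product: 5 octa-O-benzyl-EGCG, via O-acylisourea 4 (not isolated)
Conditions: DCC (1.5 equiv), DMAP (0.3 equiv), CH2Cl2, 0 °C → rt
Reagents that add atoms: none
Why: Steglich esterification, in which DCC activates the acid as its O-acylisourea and DMAP transfers the galloyl group to the hindered axial 3-OH; the C3–O bond is not broken, so the (2R,3R) configuration is retained, and this is the standard way of galloylating benzyl-protected flavan-3-ols.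

Step 3
Reactants: 5 octa-O-benzyl-EGCG
Product: 7 8-formyl-octa-O-benzyl-EGCG, via C8-iminium chloride 6 (not isolated)
Conditions: POCl3, DMF, 0 → 50 °C; then ice-water
Reagents that add atoms: N,N-dimethylformamide CN(C)C=O; water O
Why: Vilsmeier–Haack formylation, expected at C8 of ring D (ortho to O1 and the 7-benzyloxy group, para to the 5-benzyloxy group) because ring D is the only phloroglucinol-type ring and C8 is where O-alkylated flavan-3-ols undergo electrophilic substitution, while rings E and G are far less nucleophilic; no stereocentre is touched.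

Step 4
Reactants: 7 8-formyl-octa-O-benzyl-EGCG; 8 3,5-bis(benzyloxy)phenol
Product: 10 benzhydrol 8-{[2,4-bis(benzyloxy)-6-hydroxyphenyl](hydroxy)methyl}-octa-O-benzyl-EGCG (both carbinol epimers), via bromomagnesium 3,5-bis(benzyloxy)phenoxide 9 (not isolated)
Conditions: 8, EtMgBr, Et2O, 0 °C; solvent exchange to CH2Cl2; then 7, 0 °C → rt; pH 7 buffer
Reagents that add atoms: none
Why: Magnesium phenoxide-mediated ortho-specific hydroxyalkylation of a phenol with an aldehyde (Friedel–Crafts-type phenol–aldehyde addition), in which the aldehyde bound to magnesium is delivered to the ortho carbon through a six-membered chelate; the two ortho positions of 8 are equivalent, the phenoxide does not attack the gallate ester, and the new carbinol centre may form as either epimer because it is erased in step 8.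

Step 5
Reactants: 11 3,4-bis(benzyloxy)benzaldehyde
Product: 12 1,2-bis(benzyloxy)-4-ethynylbenzene
Conditions: dimethyl (1-diazo-2-oxopropyl)phosphonate, K2CO3, MeOH/THF, rt
Reagents that add atoms: dimethyl (1-diazo-2-oxopropyl)phosphonate CC(=O)C(=[N+]=[N-])P(=O)(OC)OC
Why: Seyferth–Gilbert homologation in its Ohira–Bestmann form, in which methanolysis of the reagent gives the diazomethylphosphonate anion that converts the aldehyde into the terminal alkyne through a vinylidene 1,2-shift; benzyl ethers are inert.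

Step 6
Reactants: 12 1,2-bis(benzyloxy)-4-ethynylbenzene
Product: 13 (Z)-2-[3,4-bis(benzyloxy)phenyl]ethenyl acetate
Conditions: AcOH, [RuCl2(p-cymene)]2 (1 mol%), P(4-ClC6H4)3 (3 mol%), DMAP (4 mol%), toluene, 60 °C
Reagents that add atoms: acetic acid CC(=O)O
Why: Ruthenium-catalysed anti-Markovnikov hydro-oxycarbonylation of a terminal alkyne, in which acetate attacks the α-carbon of a ruthenium vinylidene and protodemetalation gives the (Z)-enol ester; this fixes the cis relation later found between C2 and C3.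

Step 7
Reactants: 13 (Z)-2-[3,4-bis(benzyloxy)phenyl]ethenyl acetate
Product: 15 benzyl (Z)-2-[3,4-bis(benzyloxy)phenyl]ethenyl carbonate, via lithium (Z)-enolate 14 (not isolated)
Conditions: MeLi (2.1 equiv), THF, −78 → 0 °C; then ClCO2Bn (2.2 equiv), DMPU, −78 °C → rt
Reagents that add atoms: benzyl chloroformate O=C(Cl)OCc1ccccc1
Why: Cleavage of the enol acetate by methyllithium gives the lithium enolate with retention of the (Z) geometry, and the hard electrophile benzyl chloroformate acylates it on oxygen (enolate O-acylation), so that the enol oxygen becomes a poor donor and carries a group removable by hydrogenolysis.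

Step 8
Reactants: 10 benzhydrol 8-{[2,4-bis(benzyloxy)-6-hydroxyphenyl](hydroxy)methyl}-octa-O-benzyl-EGCG; 15 benzyl (Z)-2-[3,4-bis(benzyloxy)phenyl]ethenyl carbonate
Product: 17 3-O-benzyloxycarbonyl derivative of the benzyl-protected target [upper unit (2R,3R,4S) all-cis; lower unit (2R,3R)], via (E)-o-quinone methide 16 (not isolated)
Conditions: 3,3'-bis(2,4,6-triisopropylphenyl)-1,1'-binaphthyl-2,2'-diyl N-triflylphosphoramide (10 mol%, the antipode that gives 4S), 15 (3 equiv), 5 Å MS, CH2Cl2, −40 → 0 °C, slow addition of 10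
Reagents that add atoms: none
Why: Proposed new method: the chiral Brønsted acid ionises the doubly benzylic carbinol of 10 to the hydrogen-bonded (E)-o-quinone methide 16, whose O1=C8a–C4a=C4 array acts as the 4π heterodiene of an inverse-electron-demand hetero-Diels–Alder reaction with the electron-rich (Z)-alkene 15, the closest known reaction type being the chiral phosphoric acid or N-triflylphosphoramide catalysed [4+2] cycloaddition of o-quinone methides from o-hydroxybenzhydrols with styrenes and β-alkylstyrenes to give 2,4-cis-flavans, which has not been shown for a β-acyloxystyrene. Ring C is closed by a concerted but asynchronous [4+2] cycloaddition in which C4–C3 bonding runs ahead of O1–C2 bonding (at the stepwise limit a 6-exo-trig closure of O1 onto the para-benzyloxybenzylic cation at C2). The regiochemistry needed (C4 to C3, O1 to C2) should follow because the 4'-benzyloxy group of ring B stabilises positive charge at C2 while the acylated enol oxygen is a poor donor, so 15 reacts as a styrene and not as an enol ether. C2 and C3 become cis because addition to the (Z)-alkene is suprafacial, and C4 becomes cis to both because the aryl group and the carbonate sit endo under the (E)-methide, which gives the all-cis triad. The absolute sense (2R,3R,4S) depends on the methide face that is attacked and is to be secured by the chiral counter-anion, the two facial isomers being diastereomers (enantiopure lower unit) that can be separated. Chemoselectivity rests on the protecting pattern: the only free ortho-OH is on ring A, so the methide forms on ring A and not on ring D, and slow addition of 10 to an excess of 15 keeps self-condensation through ring A down.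

Step 9
Reactants: 17 3-O-benzyloxycarbonyl derivative of the benzyl-protected target
Product: 18 CNP0246304.3
Conditions: H2 (1 atm), Pd(OH)2/C, THF/MeOH/H2O, rt
Reagents that add atoms: none
Why: Palladium-catalysed hydrogenolysis should cleave the twelve benzyl ethers and the benzyl carbonate (which then loses CO2 to free the upper 3-OH) under neutral conditions that leave the gallate ester, the C4–C8 interflavan bond and the cyclic benzylic C2–O1 bonds intact, as in the deprotection of benzylated procyanidin gallates; no stereocentre is affected.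

**Compound list**

1 | (−)-epigallocatechin (EGC), (2R,3R) | O[C@@H]1Cc2c(O)cc(O)cc2O[C@@H]1c1cc(O)c(O)c(O)c1 | starting material

2 | penta-O-benzyl-EGC: (2R,3R)-5,7-bis(benzyloxy)-2-[3,4,5-tris(benzyloxy)phenyl]chroman-3-ol | O[C@@H]1Cc2c(OCc3ccccc3)cc(OCc3ccccc3)cc2O[C@@H]1c1cc(OCc2ccccc2)c(OCc2ccccc2)c(OCc2ccccc2)c1 | intermediate

3 | 3,4,5-tris(benzyloxy)benzoic acid | O=C(O)c1cc(OCc2ccccc2)c(OCc2ccccc2)c(OCc2ccccc2)c1 | starting material

4 | O-acylisourea: N,N'-dicyclohexyl-O-[3,4,5-tris(benzyloxy)benzoyl]isourea | O=C(OC(=NC1CCCCC1)NC1CCCCC1)c1cc(OCc2ccccc2)c(OCc2ccccc2)c(OCc2ccccc2)c1 | intermediate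

5 | octa-O-benzyl-EGCG: (2R,3R)-5,7-bis(benzyloxy)-2-[3,4,5-tris(benzyloxy)phenyl]chroman-3-yl 3,4,5-tris(benzyloxy)benzoate | O=C(O[C@@H]1Cc2c(OCc3ccccc3)cc(OCc3ccccc3)cc2O[C@@H]1c1cc(OCc2ccccc2)c(OCc2ccccc2)c(OCc2ccccc2)c1)c1cc(OCc2ccccc2)c(OCc2ccccc2)c(OCc2ccccc2)c1 | intermediate

6 | C8-iminium chloride: 8-[(dimethyliminio)methyl]-octa-O-benzyl-EGCG chloride, (2R,3R) | O=C(O[C@@H]1Cc2c(OCc3ccccc3)cc(OCc3ccccc3)c(C=[N+](C)C)c2O[C@@H]1c1cc(OCc2ccccc2)c(OCc2ccccc2)c(OCc2ccccc2)c1)c1cc(OCc2ccccc2)c(OCc2ccccc2)c(OCc2ccccc2)c1.[Cl-] | intermediate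

7 | 8-formyl-octa-O-benzyl-EGCG, (2R,3R) | O=C(O[C@@H]1Cc2c(OCc3ccccc3)cc(OCc3ccccc3)c(C=O)c2O[C@@H]1c1cc(OCc2ccccc2)c(OCc2ccccc2)c(OCc2ccccc2)c1)c1cc(OCc2ccccc2)c(OCc2ccccc2)c(OCc2ccccc2)c1 | intermediate

8 | 3,5-bis(benzyloxy)phenol | Oc1cc(OCc2ccccc2)cc(OCc2ccccc2)c1 | starting material

9 | bromomagnesium 3,5-bis(benzyloxy)phenoxide | Br[Mg]Oc1cc(OCc2ccccc2)cc(OCc2ccccc2)c1 | intermediate

10 | benzhydrol 8-{[2,4-bis(benzyloxy)-6-hydroxyphenyl](hydroxy)methyl}-octa-O-benzyl-EGCG, both carbinol epimers, lower unit (2R,3R) | O=C(O[C@@H]1Cc2c(OCc3ccccc3)cc(OCc3ccccc3)c(C(O)c3c(O)cc(OCc4ccccc4)cc3OCc4ccccc4)c2O[C@@H]1c1cc(OCc2ccccc2)c(OCc2ccccc2)c(OCc2ccccc2)c1)c1cc(OCc2ccccc2)c(OCc2ccccc2)c(OCc2ccccc2)c1 | intermediate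

11 | 3,4-bis(benzyloxy)benzaldehyde | O=Cc1ccc(OCc2ccccc2)c(OCc2ccccc2)c1 | starting material

12 | 1,2-bis(benzyloxy)-4-ethynylbenzene | C#Cc1ccc(OCc2ccccc2)c(OCc2ccccc2)c1 | intermediate

13 | (Z)-2-[3,4-bis(benzyloxy)phenyl]ethenyl acetate | CC(=O)O/C=C\c1ccc(OCc2ccccc2)c(OCc2ccccc2)c1 | intermediate

14 | lithium (Z)-2-[3,4-bis(benzyloxy)phenyl]ethenolate | [Li]O/C=C\c1ccc(OCc2ccccc2)c(OCc2ccccc2)c1 | intermediate

15 | benzyl (Z)-2-[3,4-bis(benzyloxy)phenyl]ethenyl carbonate | O=C(OCc1ccccc1)O/C=C\c1ccc(OCc2ccccc2)c(OCc2ccccc2)c1 | intermediate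

16 | (E)-o-quinone methide of ring A: 3,5-bis(benzyloxy)-6-[(E)-(octa-O-benzyl-EGCG-8-yl)methylidene]cyclohexa-2,4-dien-1-one, lower unit (2R,3R) | O=C(O[C@@H]1Cc2c(OCc3ccccc3)cc(OCc3ccccc3)c(/C=C3/C(=O)C=C(OCc4ccccc4)C=C3OCc4ccccc4)c2O[C@@H]1c1cc(OCc2ccccc2)c(OCc2ccccc2)c(OCc2ccccc2)c1)c1cc(OCc2ccccc2)c(OCc2ccccc2)c(OCc2ccccc2)c1 | intermediate

17 | 3-O-benzyloxycarbonyl derivative of the benzyl-protected target; upper unit (2R,3R,4S) all-cis, lower unit (2R,3R) | O=C(O[C@@H]1Cc2c(OCc3ccccc3)cc(OCc3ccccc3)c([C@@H]3c4c(OCc5ccccc5)cc(OCc5ccccc5)cc4O[C@H](c4ccc(OCc5ccccc5)c(OCc5ccccc5)c4)[C@@H]3OC(=O)OCc3ccccc3)c2O[C@@H]1c1cc(OCc2ccccc2)c(OCc2ccccc2)c(OCc2ccccc2)c1)c1cc(OCc2ccccc2)c(OCc2ccccc2)c(OCc2ccccc2)c1 | intermediate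

18 | CNP0246304.3; upper unit (2R,3R,4S), lower unit (2R,3R) | O=C(O[C@@H]1Cc2c(O)cc(O)c([C@@H]3c4c(O)cc(O)cc4O[C@H](c4ccc(O)c(O)c4)[C@@H]3O)c2O[C@@H]1c1cc(O)c(O)c(O)c1)c1cc(O)c(O)c(O)c1 | target

**Step count and risks**

Total step count: 9. Longest linear sequence: 6 steps (steps 1, 2, 3, 4, 8, 9; the branch through steps 5, 6, 7, 8, 9 has 5).

Steps most likely to fail:

1. Step 8 (Proposed new method). The quinone methide may be too weak an electrophile for the acyloxystyrene, so that self-condensation of 10 through its nucleophilic ring A overtakes cycloaddition. C–C bond formation may also run so far ahead that the (Z) geometry is lost or the carbonate carbonyl captures the C2 cation. Facial or endo selectivity may be poor, and the 5-benzyloxy group next to the methide carbon may erode the (E) preference of the methide on which the 2,4-cis outcome rests. The fallback uses known chemistry, sets out from 10 and alkyne 12, and rejoins the route at 18. Acid-catalysed [4+2] addition of the o-quinone methide to the arylalkyne (TfOH cat. or the acid of step 8, CH2Cl2) should give the 2,4-diaryl-4H-chromene F1, whose C4 epimers are separable diastereomers. Hydroboration–oxidation (BH3·THF, 0 °C; then NaBO3·4H2O) anti to the C4 aryl group should give the 2,3-trans-3,4-trans alcohol F2. Dess–Martin oxidation should give the flavan-3-one F3. Reduction with LiBH(s-Bu)3 at −78 °C, anti to the two cis aryl groups as in the conversion of catechins into epicatechins, should give the all-cis alcohol F4. Hydrogenolysis of F4 under the conditions of step 9 gives 18.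

2. Step 4. Addition of the magnesium phenoxide to the hindered, electron-rich aldehyde may be slow, and the doubly activated carbinol may ionise on magnesium and take up a second phenol (over-arylation). The fallback reverses the polarity, sets out from 5 and 8, and returns to 10. Iodination of 5 (NIS, CH2Cl2, 0 °C) should give the 8-iodide F5. Iodine–magnesium exchange (iPrMgCl·LiCl, THF, −30 °C, where the hindered gallate ester is tolerated) should give the arylmagnesium chloride F6. In parallel, ortho-specific formylation of 8 (MgCl2, Et3N, paraformaldehyde, MeCN, reflux) should give 2-hydroxy-4,6-bis(benzyloxy)benzaldehyde F7, which iPrMgCl converts in the flask into its chloromagnesium phenoxide F8. Addition of F6 to F8 (THF, −30 → 0 °C) and neutral work-up gives 10.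

3. Step 3. Formylation may occur at C6 as well as C8, or conversion may stop short on this crowded ring. The fallback sets out from 5 and returns to 7. Bromination with NBS (CH2Cl2, −78 → 0 °C), which is C8-selective for O-benzylated flavan-3-ols, should give the 8-bromide F9. Suzuki–Miyaura coupling with vinylboronic acid pinacol ester (Pd(OAc)2, SPhos, K3PO4, toluene/H2O, 80 °C) should give the 8-vinyl compound F10. Lemieux–Johnson cleavage (OsO4 cat., NaIO4, 2,6-lutidine, dioxane/H2O) gives 7.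

**Further compounds**

F1 | step 8 | 5,7-bis(benzyloxy)-2-[3,4-bis(benzyloxy)phenyl]-4-(octa-O-benzyl-EGCG-8-yl)-4H-chromene, 4-aryl α (4S) | O=C(O[C@@H]1Cc2c(OCc3ccccc3)cc(OCc3ccccc3)c([C@@H]3c4c(OCc5ccccc5)cc(OCc5ccccc5)cc4OC(c4ccc(OCc5ccccc5)c(OCc5ccccc5)c4)=C3)c2O[C@@H]1c1cc(OCc2ccccc2)c(OCc2ccccc2)c(OCc2ccccc2)c1)c1cc(OCc2ccccc2)c(OCc2ccccc2)c(OCc2ccccc2)c1

F2 | step 8 | benzyl-protected dimer, upper unit (2R,3S,4S), 2,3-trans-3,4-trans | O=C(O[C@@H]1Cc2c(OCc3ccccc3)cc(OCc3ccccc3)c([C@@H]3c4c(OCc5ccccc5)cc(OCc5ccccc5)cc4O[C@H](c4ccc(OCc5ccccc5)c(OCc5ccccc5)c4)[C@H]3O)c2O[C@@H]1c1cc(OCc2ccccc2)c(OCc2ccccc2)c(OCc2ccccc2)c1)c1cc(OCc2ccccc2)c(OCc2ccccc2)c(OCc2ccccc2)c1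

F3 | step 8 | upper-unit flavan-3-one: 5,7-bis(benzyloxy)-2-[3,4-bis(benzyloxy)phenyl]-4-(octa-O-benzyl-EGCG-8-yl)chroman-3-one, (2R,4S), 2,4-cis | O=C(O[C@@H]1Cc2c(OCc3ccccc3)cc(OCc3ccccc3)c([C@@H]3c4c(OCc5ccccc5)cc(OCc5ccccc5)cc4O[C@H](c4ccc(OCc5ccccc5)c(OCc5ccccc5)c4)C3=O)c2O[C@@H]1c1cc(OCc2ccccc2)c(OCc2ccccc2)c(OCc2ccccc2)c1)c1cc(OCc2ccccc2)c(OCc2ccccc2)c(OCc2ccccc2)c1

F4 | step 8 | benzyl-protected target, upper unit (2R,3R,4S), all-cis, free 3-OH | O=C(O[C@@H]1Cc2c(OCc3ccccc3)cc(OCc3ccccc3)c([C@@H]3c4c(OCc5ccccc5)cc(OCc5ccccc5)cc4O[C@H](c4ccc(OCc5ccccc5)c(OCc5ccccc5)c4)[C@@H]3O)c2O[C@@H]1c1cc(OCc2ccccc2)c(OCc2ccccc2)c(OCc2ccccc2)c1)c1cc(OCc2ccccc2)c(OCc2ccccc2)c(OCc2ccccc2)c1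

F5 | step 4 | 8-iodo-octa-O-benzyl-EGCG, (2R,3R) | O=C(O[C@@H]1Cc2c(OCc3ccccc3)cc(OCc3ccccc3)c(I)c2O[C@@H]1c1cc(OCc2ccccc2)c(OCc2ccccc2)c(OCc2ccccc2)c1)c1cc(OCc2ccccc2)c(OCc2ccccc2)c(OCc2ccccc2)c1

F6 | step 4 | 8-(chloromagnesio)-octa-O-benzyl-EGCG, (2R,3R) | O=C(O[C@@H]1Cc2c(OCc3ccccc3)cc(OCc3ccccc3)c([Mg]Cl)c2O[C@@H]1c1cc(OCc2ccccc2)c(OCc2ccccc2)c(OCc2ccccc2)c1)c1cc(OCc2ccccc2)c(OCc2ccccc2)c(OCc2ccccc2)c1

F7 | step 4 | 2-hydroxy-4,6-bis(benzyloxy)benzaldehyde | O=Cc1c(O)cc(OCc2ccccc2)cc1OCc2ccccc2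

F8 | step 4 | chloromagnesium phenoxide of 2-hydroxy-4,6-bis(benzyloxy)benzaldehyde | O=Cc1c(O[Mg]Cl)cc(OCc2ccccc2)cc1OCc2ccccc2

F9 | step 3 | 8-bromo-octa-O-benzyl-EGCG, (2R,3R) | O=C(O[C@@H]1Cc2c(OCc3ccccc3)cc(OCc3ccccc3)c(Br)c2O[C@@H]1c1cc(OCc2ccccc2)c(OCc2ccccc2)c(OCc2ccccc2)c1)c1cc(OCc2ccccc2)c(OCc2ccccc2)c(OCc2ccccc2)c1

F10 | step 3 | 8-vinyl-octa-O-benzyl-EGCG, (2R,3R) | O=C(O[C@@H]1Cc2c(OCc3ccccc3)cc(OCc3ccccc3)c(C=C)c2O[C@@H]1c1cc(OCc2ccccc2)c(OCc2ccccc2)c(OCc2ccccc2)c1)c1cc(OCc2ccccc2)c(OCc2ccccc2)c(OCc2ccccc2)c1
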